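The meeting took up one question: how much of the electrophile has reacted at the end of flasks theta, eta and delta, which differ in their free base.

    acid set free + free base ⇌ salt of the base (K1 = 270 M⁻¹, k1 = 0.96 M⁻¹ s⁻¹)
    electrophile + nucleophile ⇌ acid set free + product (K2 = 0.80, k2 = 0.30 M⁻¹ s⁻¹)
    nucleophile + acid set free ⇌ protonated nucleophile, settled at all times (K3 = 50000 M⁻¹)

in all of them: electrophile 0.10 M; nucleophile 0.105 M; time 15 min
- theta: free base 0.110 M
- eta: free base 0.220 M
- delta: free base 0.440 M

- part of the electrophile that has reacted at the end, theta
- part of the electrophile that has reacted at the end, eta
- part of the electrophile that has reacted at the end, delta
- what raising the concentration of free base from its lowest to its highest value here does to the part of the electrophile that has reacted (changes below 5 percentage points count as none) (it falls / no change / it rises)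

Minutes. The first speaker turned step 2 into a time: at theta's charges, the forward half-life of the electrophile is 0.37 min, short against the 15 min allowed. She therefore expected the first reaction to be over early.

The second speaker asked who takes the acid set free. He compared K3[nucleophile], 5200, with K1[free base], 30, at theta's start, and argued that the nucleophile takes it first.

As secretary, I reckoned the consequence myself. Each product then costs two nucleophiles, one that reacts and one parked as protonated nucleophile. The 0.105 M charged is less than the 0.200 M that this price demands, so the nucleophile is the limiting reagent. Conversion should stop at the stall conversion, half the nucleophile charged divided by the electrophile charged: 52.5 %. Each salt of the base formed frees one nucleophile, worth half a product. My reckoning therefore gives a stall and a rule for the surplus, but no end values.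

The forecast gave 59 %, 65 % and 71 %, with the trend: it rises. Its ground was that “conversion stalls near 52% within a minute or two”, the same stall as mine, and it went on to figures where my reckoning stopped.

The simulation gives 59.5 %, 63.9 % and 69.3 %, and the trend: it rises, by 9.8 percentage points. That gap between delta and theta is due to the difference in free base. The forecast stands within the margin on each value, and its trend is right.

Part of theta's conversion rests on the step to the salt of the base: without that step, theta ends at 52.3 % instead of 59.5 %, beside the stall conversion of 52.5 %. At its end theta holds 0.0148 M of salt of the base, and the rule turns this into 59.9 %, beside the simulated 59.5 %. A neighbouring flask, theta with 0.40 M of electrophile, has a stall conversion of 13.1 %. Its 0.0323 M of salt of the base raises that to 17.1 %, and the simulated flask stands at 17.3 %.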